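**Plan** (target numbered as an 8-oxabicyclo[5.2.1]decane-6,9,10-trione: C1 and C7 are the prenylated bridgeheads, O8–C9(=O) is the lactone, C10 the bridging ketone, C5 the CH–isobutyryl carbon)
1. Retrosynthetic cuts, in order: the C5–acyl bond (aldol/oxidation); then O8–C7 and C9–C1 together, which removes CO2 and leaves the C1 enolate of a 2,4-diprenylated cyclooctane-1,3-dione; then that enolate back to a silyloxycyclobutanone fused to a cyclohexane (retro-aldol ring expansion, ketene [2+2]); then the cyclohexanone by two conjugate additions to (R)-4-prenylcyclohexenone.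
2. Enabling feature: C1 and C7 are the two α-carbons of the C10 ketone. C7 is also α to the C6 ketone, so it is the easily oxidised enol carbon of a β-diketone. C1 is the γ-carbon, whose enolate is formed regiospecifically when the four-membered ring opens. A carboxylate on C1 sits 1,3 to C7, so O8–C7 closure gives the five-membered lactone bridge across the eight-membered ring.
3. Forward order: six-membered ring, then fused four-membered ring, then (key step) eight-membered carbocycle and lactone in one flask, then C5 acylation.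
4. Stereochemistry: C3 from enamine catalysis; C4 by copper-mediated addition anti to the C3 prenyl group; C1 and C7 in the key step; C5 by equilibration.

Key step: step 10

Assumption: the C5 configuration of the target is taken to be the thermodynamically preferred one for this enolisable β-diketone methine (isobutyryl trans to the neighbouring homoprenyl group), so it is set by equilibration. Reagents named without a number are commercial; the homoprenyl Grignard reagent is made from commercial 5-bromo-2-methylpent-2-ene.

**Step 1**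
Reactants: 1 2-methylbut-3-en-2-ol
Product: 3 5-methylhex-4-enal, via allyl vinyl ether 2 (not isolated)
Conditions: ethyl vinyl ether (excess), H3PO4 (cat.), 125 °C, sealed vessel
Reagents that add atoms: ethyl vinyl ether, C=COCC
Why: Acid-catalysed transetherification gives the tertiary allyl vinyl ether, whose Claisen rearrangement moves the vinyl unit to the alkene terminus and should give the γ,δ-unsaturated aldehyde.

**Step 2**
Reactants: 3 5-methylhex-4-enal
Product: 5 (R)-4-(3-methylbut-2-en-1-yl)cyclohex-2-en-1-one, via keto aldehyde 4 (not isolated)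
Conditions: methyl vinyl ketone, (R)-α,α-diphenylprolinol trimethylsilyl ether (10 mol %), ethyl 3,4-dihydroxybenzoate (20 mol %), neat, 4 °C; then KOH, Bu4NOH (cat.), Et2O/THF/H2O, reflux
Reagents that add atoms: methyl vinyl ketone, C=CC(C)=O
Why: Enamine-catalysed Michael addition followed by intramolecular aldol condensation (Robinson-type annulation) builds the ring; the diarylsilyloxymethyl group shields one enamine face, so the (R)-catalyst should give the (R)-configured centre.

**Step 3**
Reactants: 5 (R)-4-(3-methylbut-2-en-1-yl)cyclohex-2-en-1-one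
Product: 7 (R)-3-methyl-4-(3-methylbut-2-en-1-yl)cyclohex-2-en-1-one, via silyl enol ether 6 (not isolated)
Conditions: MeMgBr, CuBr·SMe2 (10 mol %), TMSCl, THF, −78 °C; Et3N, pentane, filtration; then Pd(OAc)2 (1.1 equiv), MeCN, rt
Reagents that add atoms: methylmagnesium bromide, C[Mg]Br
Why: Copper-catalysed conjugate addition with silyl trapping followed by Saegusa–Ito oxidation should re-form the enone with the methyl group on the β-carbon; the C4 centre is untouched and the transient methine centre is destroyed again.

**Step 4**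
Reactants: 7 (R)-3-methyl-4-(3-methylbut-2-en-1-yl)cyclohex-2-en-1-one
Product: 9 (3S,4R)-3-methyl-3-(4-methylpent-3-en-1-yl)-4-(3-methylbut-2-en-1-yl)cyclohexan-1-one, via silyl enol ether 8 (not isolated)
Conditions: (4-methylpent-3-en-1-yl)magnesium bromide, CuBr·SMe2 (20 mol %), TMSCl, THF, −78 → −30 °C; then 1 M HCl, 0 °C
Reagents that add atoms: (4-methylpent-3-en-1-yl)magnesium bromide, CC(C)=CCC[Mg]Br
Why: Copper-mediated conjugate addition to the β,β-disubstituted enone should occur anti to the adjacent C4 prenyl group (axial attack on the half-chair with that group pseudo-axial), which sets the quaternary centre with homoprenyl trans to prenyl.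

**Step 5**
Reactants: 9 (3S,4R)-3-methyl-3-(4-methylpent-3-en-1-yl)-4-(3-methylbut-2-en-1-yl)cyclohexan-1-one
Product: 12 (4S,5S)-5-methyl-2-methylidene-5-(4-methylpent-3-en-1-yl)-4-(3-methylbut-2-en-1-yl)cyclohexan-1-one, via Mannich base 10 (not isolated), via ammonium iodide 11 (not isolated)
Conditions: LDA, THF, −78 °C; dimethyl(methylidene)ammonium iodide, −78 → 0 °C; then MeI, MeOH, rt; then NaHCO3 aq., CH2Cl2, rt; product used at once
Reagents that add atoms: dimethyl(methylidene)ammonium iodide, C=[N+](C)C.[I-]
Why: Kinetic deprotonation should take place at the CH2 remote from the quaternary carbon, and Mannich reaction, N-methylation and E1cB elimination then give the α-methylene ketone on that side only.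

**Step 6**
Reactants: 12 (4S,5S)-5-methyl-2-methylidene-5-(4-methylpent-3-en-1-yl)-4-(3-methylbut-2-en-1-yl)cyclohexan-1-one
Product: 13 trimethyl{[(4S,5S)-5-methyl-5-(4-methylpent-3-en-1-yl)-2,4-bis(3-methylbut-2-en-1-yl)cyclohex-1-en-1-yl]oxy}silane
Conditions: (2-methylprop-1-en-1-yl)magnesium bromide, CuBr·SMe2 (10 mol %), TMSCl, THF, −78 °C; Et3N, pentane, cold NaHCO3 aq.
Reagents that add atoms: (2-methylprop-1-en-1-yl)magnesium bromide, CC(C)=C[Mg]Br; chlorotrimethylsilane, C[Si](C)(C)Cl
Why: Conjugate addition of the alkenylcopper species to the exocyclic enone completes the prenyl side chain and the enolate is silylated in situ, so the tetrasubstituted enol ether should form regiospecifically, which direct enolisation of the ketone could not guarantee.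

**Step 7**
Reactants: 13 trimethyl{[(4S,5S)-5-methyl-5-(4-methylpent-3-en-1-yl)-2,4-bis(3-methylbut-2-en-1-yl)cyclohex-1-en-1-yl]oxy}silane
Product: 14 8,8-dichloro-3-methyl-3-(4-methylpent-3-en-1-yl)-4,6-bis(3-methylbut-2-en-1-yl)-1-(trimethylsilyloxy)bicyclo[4.2.0]octan-7-one
Conditions: Cl2CHCOCl (slow addition), Et3N, hexane, 0 °C → rt
Reagents that add atoms: dichloroacetyl chloride, O=C(Cl)C(Cl)Cl
Why: Thermal [2+2] cycloaddition of dichloroketene to the electron-rich enol ether joins the ketene carbonyl carbon to the nucleophilic prenyl-bearing carbon and gives the cis-fused cyclobutanone, expected on the face anti to the pseudo-axial C3 methyl group; the ring-fusion configuration is erased in step 10.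

**Step 8**
Reactants: 14 8,8-dichloro-3-methyl-3-(4-methylpent-3-en-1-yl)-4,6-bis(3-methylbut-2-en-1-yl)-1-(trimethylsilyloxy)bicyclo[4.2.0]octan-7-one
Product: 15 3-methyl-3-(4-methylpent-3-en-1-yl)-4,6-bis(3-methylbut-2-en-1-yl)-1-(trimethylsilyloxy)bicyclo[4.2.0]octan-7-one
Conditions: Zn dust, AcOH, i-PrOH/H2O, 0 °C → rt
Reagents that add atoms: none
Why: Zinc should reduce both α-C–Cl bonds of the α,α-dichloroketone through zinc enolates and leave the hindered tertiary silyl ether in place, as in the dichloroketene route to cycloalkane-1,3-diones.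

**Step 9**
Reactants: 15 3-methyl-3-(4-methylpent-3-en-1-yl)-4,6-bis(3-methylbut-2-en-1-yl)-1-(trimethylsilyloxy)bicyclo[4.2.0]octan-7-one
Product: 16 3-methyl-3-(4-methylpent-3-en-1-yl)-4,6,8-tris(3-methylbut-2-en-1-yl)-1-(trimethylsilyloxy)bicyclo[4.2.0]octan-7-one
Conditions: LDA, THF, −78 °C; prenyl bromide, DMPU, −78 → −40 °C
Reagents that add atoms: 1-bromo-3-methylbut-2-ene, CC(C)=CCBr
Why: The cyclobutanone has only one enolisable position and its lithium enolate should be alkylated by the allylic bromide; the new C8 centre may form as a mixture of epimers, which converge in step 10.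

**Step 10**
Reactants: 16 3-methyl-3-(4-methylpent-3-en-1-yl)-4,6,8-tris(3-methylbut-2-en-1-yl)-1-(trimethylsilyloxy)bicyclo[4.2.0]octan-7-one
Product: 20 (1R,3S,4S,7S)-4-methyl-4-(4-methylpent-3-en-1-yl)-1,3,7-tris(3-methylbut-2-en-1-yl)-8-oxabicyclo[5.2.1]decane-6,9,10-trione, via enolate 17 (not isolated), via carboxylate 18 (not isolated), via iodane 19 (not isolated)
Conditions: TASF (1.2 equiv), CO2 (1 atm, saturated solution), THF/DMF, high dilution, −78 → −20 °C; then PhI(OAc)2 (1.2 equiv), −20 → 0 °C, dark, CO2 atmosphere kept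
Reagents that add atoms: carbon dioxide, O=C=O
Why: Proposed new method: fluoride removes the bridgehead silyl group of 16 and the strained cyclobutanolate undergoes retro-aldol fission of the ring-fusion bond (C1–C6 of the bicyclooctanone), which expands the six-membered ring to the cyclooctane-1,3-dione and releases its tetrasubstituted enolate 17 regiospecifically at the carbon that becomes C1 of the target; CO2 traps it as carboxylate 18, and PhI(OAc)2 then converts the β-diketone enol at the future C7 into iodane 19, from which the carboxylate oxygen expels iodobenzene. The closest known reaction types are the fluoride- or acid-induced two-carbon ring expansion of 1-silyloxybicyclo[n.2.0]alkanones to cycloalkane-1,3-diones, the carboxylation of regiospecifically generated enolates with CO2, and the iodine(III)-mediated α-acyloxylation and keto-acid lactonisation of β-dicarbonyl compounds; what is new is their union in one flask and the closure at a fully substituted carbon. The eight-membered carbocycle arises by fragmentation (ring expansion), and the lactone closes by 5-exo-tet attack of the carboxylate oxygen on C7 across the C10 ketone. C7 is controlled by the tether, because the carboxylate can reach only the ring face on which it sits (a cis bridge), whichever epimer of the prenylated methine is carried from 16; C1 is controlled by the folded eight-membered ring, since carboxylation of the naked enolate is reversible under CO2, the C1 epimers of 18 can equilibrate, and the irreversible closure should pass through the product-like arrangement that keeps the C3 prenyl and C4 homoprenyl groups on the convex, pseudo-equatorial side. The step needs fission of the ring-fusion bond and not of the C1–C8 bond of the bicyclooctanone (relief of bicyclic strain, as in the parent ring expansions), CO2 capture ahead of proton transfer from the new β-diketone C–H (saturated CO2, low temperature, dilution), and oxidation of the enol and not of the four trisubstituted alkenes (a two-electron iodine(III) oxidant without acid activation, used in the dark so that no α-keto radical can cyclise onto a prenyl group).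

**Step 11**
Reactants: 20 (1R,3S,4S,7S)-4-methyl-4-(4-methylpent-3-en-1-yl)-1,3,7-tris(3-methylbut-2-en-1-yl)-8-oxabicyclo[5.2.1]decane-6,9,10-trione
Product: 21 5-(1-hydroxy-2-methylpropyl)-4-methyl-4-(4-methylpent-3-en-1-yl)-1,3,7-tris(3-methylbut-2-en-1-yl)-8-oxabicyclo[5.2.1]decane-6,9,10-trione
Conditions: LDA, THF, −78 °C; i-PrCHO, −78 °C; aqueous work-up
Reagents that add atoms: 2-methylpropanal, CC(C)C=O
Why: C5 is the only enolisable carbon of 20, so its lithium enolate should undergo aldol addition to the aldehyde; both new centres form as mixtures that are removed or equilibrated in step 12.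

**Step 12**
Reactants: 21 5-(1-hydroxy-2-methylpropyl)-4-methyl-4-(4-methylpent-3-en-1-yl)-1,3,7-tris(3-methylbut-2-en-1-yl)-8-oxabicyclo[5.2.1]decane-6,9,10-trione
Product: 22 (1R,3S,4R,5R,7S)-4-methyl-4-(4-methylpent-3-en-1-yl)-1,3,7-tris(3-methylbut-2-en-1-yl)-5-(2-methylpropanoyl)-8-oxabicyclo[5.2.1]decane-6,9,10-trione
Conditions: Dess–Martin periodinane, NaHCO3, CH2Cl2, rt; then Et3N (cat.), CH2Cl2, rt
Reagents that add atoms: none
Why: Dess–Martin oxidation of the β-hydroxy ketone should give the β-diketone, and the C5 methine then equilibrates through its enol to the more stable epimer with the isobutyryl group trans to the neighbouring homoprenyl group.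

**Compound list**
1 | 2-methylbut-3-en-2-ol | CC(C)(O)C=C | starting material
2 | 3-(ethenyloxy)-3-methylbut-1-ene (allyl vinyl ether) | C=COC(C)(C)C=C | intermediate
3 | 5-methylhex-4-enal | CC(C)=CCCC=O | intermediate
4 | (R)-2-(3-methylbut-2-en-1-yl)-5-oxohexanal | O=C[C@@H](CC=C(C)C)CCC(C)=O | intermediate
5 | (R)-4-(3-methylbut-2-en-1-yl)cyclohex-2-en-1-one | O=C1C=C[C@@H](CC=C(C)C)CC1 | intermediate
6 | trimethylsilyl enol ether of trans-3-methyl-4-prenylcyclohexanone (1-silyloxycyclohex-1-ene, methyl anti to prenyl) | C[Si](C)(C)OC1=C[C@H](C)[C@@H](CC=C(C)C)CC1 | intermediate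
7 | (R)-3-methyl-4-(3-methylbut-2-en-1-yl)cyclohex-2-en-1-one | O=C1C=C(C)[C@@H](CC=C(C)C)CC1 | intermediate
8 | trimethylsilyl enol ether of 9 (double bond toward the quaternary carbon) | C[Si](C)(C)OC1=C[C@](C)(CCC=C(C)C)[C@@H](CC=C(C)C)CC1 | intermediate
9 | (3S,4R)-3-methyl-3-(4-methylpent-3-en-1-yl)-4-(3-methylbut-2-en-1-yl)cyclohexan-1-one (homoprenyl trans to prenyl) | O=C1C[C@](C)(CCC=C(C)C)[C@@H](CC=C(C)C)CC1 | intermediate
10 | 6-[(dimethylamino)methyl] derivative of 9 (Mannich base, C6 epimers) | O=C1C[C@](C)(CCC=C(C)C)[C@@H](CC=C(C)C)CC1CN(C)C | intermediate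
11 | trimethylammonium iodide of 10 | O=C1C[C@](C)(CCC=C(C)C)[C@@H](CC=C(C)C)CC1C[N+](C)(C)C.[I-] | intermediate
12 | (4S,5S)-5-methyl-2-methylidene-5-(4-methylpent-3-en-1-yl)-4-(3-methylbut-2-en-1-yl)cyclohexan-1-one | O=C1C[C@](C)(CCC=C(C)C)[C@@H](CC=C(C)C)CC1=C | intermediate
13 | trimethyl{[(4S,5S)-5-methyl-5-(4-methylpent-3-en-1-yl)-2,4-bis(3-methylbut-2-en-1-yl)cyclohex-1-en-1-yl]oxy}silane | C[Si](C)(C)OC1=C(CC=C(C)C)C[C@H](CC=C(C)C)[C@@](C)(CCC=C(C)C)C1 | intermediate
14 | 8,8-dichloro-3-methyl-3-(4-methylpent-3-en-1-yl)-4,6-bis(3-methylbut-2-en-1-yl)-1-(trimethylsilyloxy)bicyclo[4.2.0]octan-7-one (cis-fused, four-membered ring anti to the C3 methyl; C3/C4 as in 9) | C[Si](C)(C)O[C@@]12C[C@](C)(CCC=C(C)C)[C@@H](CC=C(C)C)C[C@]1(CC=C(C)C)C(=O)C2(Cl)Cl | intermediate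
15 | 3-methyl-3-(4-methylpent-3-en-1-yl)-4,6-bis(3-methylbut-2-en-1-yl)-1-(trimethylsilyloxy)bicyclo[4.2.0]octan-7-one | C[Si](C)(C)O[C@@]12C[C@](C)(CCC=C(C)C)[C@@H](CC=C(C)C)C[C@]1(CC=C(C)C)C(=O)C2 | intermediate
16 | 3-methyl-3-(4-methylpent-3-en-1-yl)-4,6,8-tris(3-methylbut-2-en-1-yl)-1-(trimethylsilyloxy)bicyclo[4.2.0]octan-7-one (C8 epimers) | C[Si](C)(C)O[C@@]12C[C@](C)(CCC=C(C)C)[C@@H](CC=C(C)C)C[C@]1(CC=C(C)C)C(=O)C2CC=C(C)C | intermediate
17 | ring-expanded cyclooctane-1,3-dione enolate (enolate carbon = future C1), tris(dimethylamino)sulfonium salt | [O-]C1=C(CC=C(C)C)C[C@H](CC=C(C)C)[C@@](C)(CCC=C(C)C)CC(=O)C1CC=C(C)C.CN(C)[S+](N(C)C)N(C)C | intermediate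
18 | 2,4-dioxocyclooctane-1-carboxylate from 17 and CO2 (carboxylate on the future C1, cis to the neighbouring ring prenyl), tris(dimethylamino)sulfonium salt | CC(C)=CCC[C@]1(C)[C@@H](CC=C(C)C)C[C@@](CC=C(C)C)(C(=O)[O-])C(=O)C(CC=C(C)C)C(=O)C1.CN(C)[S+](N(C)C)N(C)C | intermediate
19 | acetoxy(phenyl)-λ3-iodanyl derivative of 18 at the β-diketone carbon (future C7) | CC(C)=CCC[C@]1(C)[C@@H](CC=C(C)C)C[C@@](CC=C(C)C)(C(=O)[O-])C(=O)C(CC=C(C)C)(I(OC(C)=O)c2ccccc2)C(=O)C1.CN(C)[S+](N(C)C)N(C)C | intermediate
20 | (1R,3S,4S,7S)-4-methyl-4-(4-methylpent-3-en-1-yl)-1,3,7-tris(3-methylbut-2-en-1-yl)-8-oxabicyclo[5.2.1]decane-6,9,10-trione | CC(C)=CCC[C@]1(C)[C@@H](CC=C(C)C)C[C@@]2(CC=C(C)C)C(=O)O[C@@](CC=C(C)C)(C(=O)C1)C2=O | intermediate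
21 | 5-(1-hydroxy-2-methylpropyl) derivative of 20 (diastereomers at C5 and the carbinol carbon) | CC(C)=CCC[C@]1(C)[C@@H](CC=C(C)C)C[C@@]2(CC=C(C)C)C(=O)O[C@@](CC=C(C)C)(C(=O)C1C(O)C(C)C)C2=O | intermediate
22 | (1R,3S,4R,5R,7S)-4-methyl-4-(4-methylpent-3-en-1-yl)-1,3,7-tris(3-methylbut-2-en-1-yl)-5-(2-methylpropanoyl)-8-oxabicyclo[5.2.1]decane-6,9,10-trione (CNP0121153.1) | CC(C)=CCC[C@]1(C)[C@@H](CC=C(C)C)C[C@@]2(CC=C(C)C)C(=O)O[C@@](CC=C(C)C)(C(=O)[C@H]1C(=O)C(C)C)C2=O | target

**Count and risks**
Total step count: 12. Longest linear sequence: 12 steps (from 1).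

Steps most likely to fail:

1. Step 10 (Proposed new method). The nascent enolate may be protonated by the newly formed β-diketone C–H before CO2 capture; the alkoxide may open toward the other cyclobutane bond; CO2 may end up on the undesired ring face; or the iodine(III) reagent may attack a side-chain alkene. The fallback separates the two bond formations and uses established reaction types. It sets out from 16: fluoride-induced ring opening under CO2 as before, but with esterification of the carboxylate in the flask (MeI), should give the methyl β-keto ester F1, whose C1 epimers can be separated. Deprotonation of the β-diketone (KHMDS, THF, −78 °C) and hydroxylation with 2-(phenylsulfonyl)-3-phenyloxaziridine should give the tertiary α-hydroxy diketone F2. Base-mediated lactonisation of the cis hydroxy ester (cat. DBU, loss of methanol) comes back to the route at 20.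

2. Step 7. Cycloaddition at the hindered tetrasubstituted enol ether may be slow, which would allow ketene oligomerisation, attack on the trisubstituted side-chain alkenes or desilylative C-acylation. The fallback runs the cycloaddition on a less hindered enol ether and brings in the C1 prenyl group last. It sets out from 9: LDA/TMSCl should give the kinetic trisubstituted silyl enol ether F3; dichloroketene then gives the cycloadduct F4; Zn/AcOH gives the cyclobutanone F5; LDA/prenyl bromide at the cyclobutanone CH2 gives F6. The cascade of step 10 applied to F6 should give the lactone F7, which lacks the C1 prenyl group. C-prenylation of its bridgehead β-keto lactone (NaH or K2CO3, prenyl bromide; retention is enforced by the bicycle) comes back to the route at 20.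

3. Step 9. The cyclobutanone enolate may lose the β-silanolate or self-condense in competition with alkylation. The fallback brings the prenyl group in with the ketene. It sets out from 13: cycloaddition with chloro(prenyl)ketene, generated from 2-chloro-5-methylhex-4-enoyl chloride (made from diethyl chloromalonate and prenyl bromide) and Et3N, should give the α-chlorocyclobutanone F8, and Zn/AcOH dechlorination comes back to the route at 16.

**Further compounds**
F1 | step 10 | methyl 6-methyl-6-(4-methylpent-3-en-1-yl)-1,3,7-tris(3-methylbut-2-en-1-yl)-2,4-dioxocyclooctane-1-carboxylate | CC(C)=CCC[C@]1(C)[C@@H](CC=C(C)C)C[C@@](CC=C(C)C)(C(=O)OC)C(=O)C(CC=C(C)C)C(=O)C1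
F2 | step 10 | methyl 3-hydroxy-6-methyl-6-(4-methylpent-3-en-1-yl)-1,3,7-tris(3-methylbut-2-en-1-yl)-2,4-dioxocyclooctane-1-carboxylate (hydroxyl cis to the ester) | CC(C)=CCC[C@]1(C)[C@@H](CC=C(C)C)C[C@@](CC=C(C)C)(C(=O)OC)C(=O)[C@](O)(CC=C(C)C)C(=O)C1
F3 | step 7 | kinetic trimethylsilyl enol ether of 9 (double bond away from the quaternary carbon) | C[Si](C)(C)OC1=CC[C@H](CC=C(C)C)[C@@](C)(CCC=C(C)C)C1
F4 | step 7 | 8,8-dichloro-3-methyl-3-(4-methylpent-3-en-1-yl)-4-(3-methylbut-2-en-1-yl)-1-(trimethylsilyloxy)bicyclo[4.2.0]octan-7-one | C[Si](C)(C)O[C@@]12C[C@](C)(CCC=C(C)C)[C@@H](CC=C(C)C)C[C@@H]1C(=O)C2(Cl)Cl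
F5 | step 7 | 3-methyl-3-(4-methylpent-3-en-1-yl)-4-(3-methylbut-2-en-1-yl)-1-(trimethylsilyloxy)bicyclo[4.2.0]octan-7-one | C[Si](C)(C)O[C@@]12C[C@](C)(CCC=C(C)C)[C@@H](CC=C(C)C)C[C@@H]1C(=O)C2
F6 | step 7 | 3-methyl-3-(4-methylpent-3-en-1-yl)-4,8-bis(3-methylbut-2-en-1-yl)-1-(trimethylsilyloxy)bicyclo[4.2.0]octan-7-one | C[Si](C)(C)O[C@@]12C[C@](C)(CCC=C(C)C)[C@@H](CC=C(C)C)C[C@@H]1C(=O)C2CC=C(C)C
F7 | step 7 | 4-methyl-4-(4-methylpent-3-en-1-yl)-3,7-bis(3-methylbut-2-en-1-yl)-8-oxabicyclo[5.2.1]decane-6,9,10-trione | CC(C)=CCC[C@]1(C)[C@@H](CC=C(C)C)C[C@H]2C(=O)O[C@@](CC=C(C)C)(C(=O)C1)C2=O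
F8 | step 9 | 8-chloro-3-methyl-3-(4-methylpent-3-en-1-yl)-4,6,8-tris(3-methylbut-2-en-1-yl)-1-(trimethylsilyloxy)bicyclo[4.2.0]octan-7-one | C[Si](C)(C)O[C@@]12C[C@](C)(CCC=C(C)C)[C@@H](CC=C(C)C)C[C@]1(CC=C(C)C)C(=O)C2(Cl)CC=C(C)C
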